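The lactone is disconnected at its C3–C4 bond (C-alpha to C-beta of the oxolan-2-one ring). Because the two 3,4,5-trimethoxyphenyl rings are identical, the exocyclic CHAr2 carbon is not stereogenic and C4 is a plain methine, so C4 can start as an unfunctionalised CH2 of an achiral 3,3-diarylpropyl chain. The key step, an enantioselective rhodium-carbene C–H insertion of the corresponding diazoacetate, forms the C3–C4 bond, closes the five-membered lactone and sets C4 in one operation. The precursor is an open-chain diazoacetate with no stereocentre. The C3 methyl group is then introduced trans to the diarylmethyl group by enolate alkylation.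

Key step: step 5

Assumption: the sense of induction of Rh2(MPPIM)4 is carried over from 3-arylpropyl diazoacetates, where the 4R catalyst is expected to give the arrangement at C-beta opposite to the one needed here; the 4S catalyst is therefore specified. Rh2(4S-MPPIM)4 is the dirhodium tetrakis-carboxamidate of methyl (4S)-2-oxo-1-(3-phenylpropanoyl)imidazolidine-4-carboxylate (divalent rhodium), made from Rh2(OAc)4 by ligand exchange if not purchased.

Step 1
Reactants: 1 3,4,5-trimethoxyphenylboronic acid; 2 methyl (E)-3-(3,4,5-trimethoxyphenyl)prop-2-enoate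
Product: 3 methyl 3,3-bis(3,4,5-trimethoxyphenyl)propanoate
Conditions: [Rh(OH)(cod)]2 (3 mol %), 1 (2.5 equiv), 1,4-dioxane/H2O 10:1, 80 °C
Reagents that add atoms: none
Why: Hayashi–Miyaura 1,4-addition, in which the aryl group passes from boron to monovalent rhodium, the aryl–rhodium species inserts the enoate at the beta carbon and water protonates the rhodium enolate; the two aryl groups are identical, so the new CHAr2 carbon is no stereocentre and no chiral ligand is needed.

Step 2
Reactants: 3 methyl 3,3-bis(3,4,5-trimethoxyphenyl)propanoate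
Product: 4 3,3-bis(3,4,5-trimethoxyphenyl)propan-1-ol
Conditions: LiAlH4, THF, 0 °C to rt; H2O, aq NaOH work-up
Reagents that add atoms: none
Why: Lithium aluminium hydride reduction of an ester to the primary alcohol, which the aryl methyl ethers and the diarylmethine tolerate.

Step 3
Reactants: 4 3,3-bis(3,4,5-trimethoxyphenyl)propan-1-ol
Product: 5 3,3-bis(3,4,5-trimethoxyphenyl)propyl 2-bromoacetate
Conditions: BrCH2COBr (1.5 equiv), NaHCO3 (3 equiv), MeCN, 0 °C
Reagents that add atoms: bromoacetyl bromide, BrCC(Br)=O
Why: O-acylation of an unhindered primary alcohol by an acyl bromide (first half of the Fukuyama diazoacetate synthesis), with solid NaHCO3 taking up HBr so that the electron-rich rings are not exposed to acid.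

Step 4
Reactants: 5 3,3-bis(3,4,5-trimethoxyphenyl)propyl 2-bromoacetate
Product: 7 3,3-bis(3,4,5-trimethoxyphenyl)propyl 2-diazoacetate, via ditosylhydrazinyl acetate 6 (not isolated)
Conditions: TsNHNHTs (2 equiv), DBU (5 equiv), THF, 0 °C
Reagents that add atoms: N,N'-ditosylhydrazine, Cc1ccc(cc1)S(=O)(=O)NNS(=O)(=O)c1ccc(C)cc1
Why: Fukuyama diazoacetate synthesis, in which the ditosylhydrazine anion displaces bromide (SN2) and DBU then induces two successive losses of p-toluenesulfinate from nitrogen, leaving the diazo group under conditions mild enough for the ester.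

Step 5
Reactants: 7 3,3-bis(3,4,5-trimethoxyphenyl)propyl 2-diazoacetate
Product: 8 (4R)-4-[bis(3,4,5-trimethoxyphenyl)methyl]oxolan-2-one
Conditions: Rh2(4S-MPPIM)4 (1 mol %), CH2Cl2, reflux, 7 added by syringe pump over 10 h
Reagents that add atoms: none
Why: The diazo carbon binds an axial site of the divalent-rhodium dimer and loses N2 to give a catalyst-bound electrophilic carbene, which inserts into one of the two enantiotopic C–H bonds at C2 of the propyl chain through a three-centre, hydride-transfer-like transition state with retention. The closest known reaction type is the enantioselective lactonisation of 3-arylpropyl diazoacetates to beta-benzyl-gamma-butyrolactones with chiral dirhodium carboxamidates (Doyle C–H insertion). The oxolan-2-one ring closes by 1,5-insertion: the carbene carbon becomes C3 and the chain CH2 becomes C4, so the C3–C4 bond and the ring form together. The C4 stereocentre is set by the catalyst alone, the (4S)-configured ester groups around the carbene being expected to select the pro-R hydrogen and so give the R lactone (R because CHAr2 outranks CH2C=O). Site selectivity is needed against the O–CH2 hydrogens (four-membered ring), the doubly benzylic methine (six-membered ring) and addition to the electron-rich arenes; the carboxamidate ligands make the carbene less electrophilic and biased towards five-ring closure, the methine is shielded between two aryl rings, and slow addition suppresses carbene dimerisation.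

Step 6
Reactants: 8 (4R)-4-[bis(3,4,5-trimethoxyphenyl)methyl]oxolan-2-one
Product: 10 peperomin C [(3S,4S)-4-[bis(3,4,5-trimethoxyphenyl)methyl]-3-methyloxolan-2-one], via lithium enolate 9 (not isolated)
Conditions: LiN(SiMe3)2 (1.1 equiv), THF, −78 °C; MeI (3 equiv), −78 to −40 °C
Reagents that add atoms: iodomethane, CI
Why: Alkylation of a lactone enolate, in which the planar lithium enolate should be methylated on the face anti to the bulky C4 diarylmethyl group, setting C3 as S (3,4-trans) under substrate control while the non-acidic C4 centre is untouched.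

Compound list
1 | 3,4,5-trimethoxyphenylboronic acid | COc1cc(cc(OC)c1OC)B(O)O | starting material
2 | methyl (E)-3-(3,4,5-trimethoxyphenyl)prop-2-enoate | COC(=O)/C=C/c1cc(OC)c(OC)c(OC)c1 | starting material
3 | methyl 3,3-bis(3,4,5-trimethoxyphenyl)propanoate | COC(=O)CC(c1cc(OC)c(OC)c(OC)c1)c1cc(OC)c(OC)c(OC)c1 | intermediate
4 | 3,3-bis(3,4,5-trimethoxyphenyl)propan-1-ol | OCCC(c1cc(OC)c(OC)c(OC)c1)c1cc(OC)c(OC)c(OC)c1 | intermediate
5 | 3,3-bis(3,4,5-trimethoxyphenyl)propyl 2-bromoacetate | BrCC(=O)OCCC(c1cc(OC)c(OC)c(OC)c1)c1cc(OC)c(OC)c(OC)c1 | intermediate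
6 | 3,3-bis(3,4,5-trimethoxyphenyl)propyl 2-[1,2-bis(4-methylbenzenesulfonyl)hydrazin-1-yl]acetate (not isolated) | Cc1ccc(cc1)S(=O)(=O)NN(CC(=O)OCCC(c1cc(OC)c(OC)c(OC)c1)c1cc(OC)c(OC)c(OC)c1)S(=O)(=O)c1ccc(C)cc1 | intermediate
7 | 3,3-bis(3,4,5-trimethoxyphenyl)propyl 2-diazoacetate | [N-]=[N+]=CC(=O)OCCC(c1cc(OC)c(OC)c(OC)c1)c1cc(OC)c(OC)c(OC)c1 | intermediate
8 | (4R)-4-[bis(3,4,5-trimethoxyphenyl)methyl]oxolan-2-one | COc1cc(C(c2cc(OC)c(OC)c(OC)c2)[C@@H]2COC(=O)C2)cc(OC)c1OC | intermediate
9 | lithium enolate of 8, lithium (3S)-3-[bis(3,4,5-trimethoxyphenyl)methyl]-2,3-dihydrofuran-5-olate (not isolated) | COc1cc(C(c2cc(OC)c(OC)c(OC)c2)[C@@H]2COC([O-])=C2)cc(OC)c1OC.[Li+] | intermediate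
10 | peperomin C, (3S,4S)-4-[bis(3,4,5-trimethoxyphenyl)methyl]-3-methyloxolan-2-one | COc1cc(C(c2cc(OC)c(OC)c(OC)c2)[C@@H]2COC(=O)[C@H]2C)cc(OC)c1OC | target

Total step count: 6. Longest linear sequence: 6 steps (from 1 and 2 to 10).

Steps most likely to fail

1. Step 5. The carbene may be diverted into addition to the electron-rich rings, insertion at the doubly benzylic methine or next to oxygen, or dimerisation. The bulky diarylmethyl group may also erode discrimination between the two enantiotopic hydrogens. The fallback sets out from 3 and comes back at 8; it makes the same C–C bond between two molecules under auxiliary control. Saponification of 3 (LiOH, THF/H2O) should give 3,3-bis(3,4,5-trimethoxyphenyl)propanoic acid F1. Activation as the mixed pivalic anhydride (PivCl, Et3N, THF, −20 °C) and acylation of lithiated (R)-4-benzyloxazolidin-2-one (n-BuLi, −78 °C) should give (4R)-4-benzyl-3-[3,3-bis(3,4,5-trimethoxyphenyl)propanoyl]oxazolidin-2-one F2. Its chelated Z-enolate (NaN(SiMe3)2, THF, −78 °C) should be alkylated by tert-butyl bromoacetate on the face away from the benzyl group (Evans alkylation) to give tert-butyl (3R)-3-{[(4R)-4-benzyl-2-oxooxazolidin-3-yl]carbonyl}-4,4-bis(3,4,5-trimethoxyphenyl)butanoate F3. Reductive removal of the auxiliary (LiBH4, THF/MeOH, 0 °C) should leave tert-butyl (3R)-3-(hydroxymethyl)-4,4-bis(3,4,5-trimethoxyphenyl)butanoate F4. TFA in CH2Cl2 should then cleave the tert-butyl ester and close the lactone to 8.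

2. Step 1. Protodeboronation of the electron-rich boronic acid may outrun the slow insertion of an enoate that is beta-aryl substituted and itself electron-rich. The fallback sets out from 2 and comes back at 3. Mizoroki–Heck arylation of 2 with 5-iodo-1,2,3-trimethoxybenzene (Pd(OAc)2 reduced in the flask to zerovalent palladium, Bu4NBr, K2CO3, DMF, 110 °C) should give methyl 3,3-bis(3,4,5-trimethoxyphenyl)prop-2-enoate F5; alkene geometry is irrelevant because the two aryl groups are identical. Hydrogenation (H2, Pd/C, EtOAc) should give 3.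

3. Step 6. Proton exchange between product and unreacted enolate may lead to double methylation, and attack anti to the diarylmethyl group may be incomplete. The fallback sets out from 8 and comes back at 10; it installs the carbon as a methylidene group and lets equilibration set the trans geometry. Formylation (NaH, HCO2Et, THF) should give (4S)-4-[bis(3,4,5-trimethoxyphenyl)methyl]-3-(hydroxymethylidene)oxolan-2-one F6 as its sodium salt. Heating this with paraformaldehyde in THF should transfer the formyl group and eliminate formate to give (4S)-4-[bis(3,4,5-trimethoxyphenyl)methyl]-3-methylideneoxolan-2-one F7. Hydrogenation (H2, Pd/C, EtOAc) should deliver hydrogen anti to the diarylmethyl group and give mainly the cis lactone (3R,4S)-4-[bis(3,4,5-trimethoxyphenyl)methyl]-3-methyloxolan-2-one F8. Epimerisation at C3 with DBU in toluene at 80 °C should bring it to the more stable trans lactone 10.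

Further compounds
F1 | step 5 | 3,3-bis(3,4,5-trimethoxyphenyl)propanoic acid | OC(=O)CC(c1cc(OC)c(OC)c(OC)c1)c1cc(OC)c(OC)c(OC)c1
F2 | step 5 | (4R)-4-benzyl-3-[3,3-bis(3,4,5-trimethoxyphenyl)propanoyl]oxazolidin-2-one | COc1cc(cc(OC)c1OC)C(CC(=O)N1[C@H](Cc2ccccc2)COC1=O)c1cc(OC)c(OC)c(OC)c1
F3 | step 5 | tert-butyl (3R)-3-{[(4R)-4-benzyl-2-oxooxazolidin-3-yl]carbonyl}-4,4-bis(3,4,5-trimethoxyphenyl)butanoate | COc1cc(cc(OC)c1OC)C(c1cc(OC)c(OC)c(OC)c1)[C@@H](CC(=O)OC(C)(C)C)C(=O)N1[C@H](Cc2ccccc2)COC1=O
F4 | step 5 | tert-butyl (3R)-3-(hydroxymethyl)-4,4-bis(3,4,5-trimethoxyphenyl)butanoate | COc1cc(cc(OC)c1OC)C(c1cc(OC)c(OC)c(OC)c1)[C@@H](CC(=O)OC(C)(C)C)CO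
F5 | step 1 | methyl 3,3-bis(3,4,5-trimethoxyphenyl)prop-2-enoate | COC(=O)C=C(c1cc(OC)c(OC)c(OC)c1)c1cc(OC)c(OC)c(OC)c1
F6 | step 6 | (4S)-4-[bis(3,4,5-trimethoxyphenyl)methyl]-3-(hydroxymethylidene)oxolan-2-one | COc1cc(C(c2cc(OC)c(OC)c(OC)c2)[C@@H]2COC(=O)C2=CO)cc(OC)c1OC
F7 | step 6 | (4S)-4-[bis(3,4,5-trimethoxyphenyl)methyl]-3-methylideneoxolan-2-one | COc1cc(C(c2cc(OC)c(OC)c(OC)c2)[C@@H]2COC(=O)C2=C)cc(OC)c1OC
F8 | step 6 | (3R,4S)-4-[bis(3,4,5-trimethoxyphenyl)methyl]-3-methyloxolan-2-one | COc1cc(C(c2cc(OC)c(OC)c(OC)c2)[C@@H]2COC(=O)[C@@H]2C)cc(OC)c1OC
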